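**Retrosynthetic overview**

- The plan rests on the C4 carbonyl carbon of ring C: it sits between C4a of the fully substituted ring A and C3, and O1 hangs on C8a next to C4a, so C4 can be carbon monoxide.
- Cutting C4a–C4, C4–C3 and O1–C2 gives iodophenol 11 (ring A with C4a–I and C8a–OH), arylalkyne 19 (ring B with C2 and C3) and CO 20. Ring C is the only ring formed, and it is formed last.
- Ring A piece 11 comes from syringol: O-benzylation, bromination at both positions ortho to the methoxy groups, two successive Br-to-OH exchanges with a benzylation between them, and iodination of the last C–H.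
- Ring B piece 19 comes from 2,5-dimethoxybenzaldehyde: Baeyer–Villiger (Dakin-type) oxidation, benzylation, Vilsmeier–Haack formylation and Ohira–Bestmann alkynylation.
- After the annulation, C3 is oxygenated by lithiation, borylation and oxidation, the 3-OH is methylated, and the three benzyl ethers are removed by hydrogenolysis.

Key step: step 11

Assumption: the target has no stereocentre and no stereogenic double bond, so no step needs stereocontrol; benzyl serves as the one protecting group for all three future phenols (C5, C7, C4').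

**Route**

Step 1
Reactants: 1 2,6-dimethoxyphenol (syringol)
Product: 2 2-(benzyloxy)-1,3-dimethoxybenzene
Conditions: BnBr, K2CO3, DMF, 60 °C
Reagents that add atoms: benzyl bromide, BrCc1ccccc1
Why: Williamson etherification; capping the phenol also moves the later brominations away from the position para to this oxygen and onto the two positions ortho to the methoxy groups.

Step 2
Reactants: 2 2-(benzyloxy)-1,3-dimethoxybenzene
Product: 3 3-(benzyloxy)-1,5-dibromo-2,4-dimethoxybenzene
Conditions: NBS (2.1 equiv), MeCN, 0 °C to rt, dark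
Reagents that add atoms: N-bromosuccinimide, O=C1CCC(=O)N1Br
Why: Electrophilic aromatic bromination; the central ether is flanked on both sides and twisted out of conjugation, so each bromine should enter ortho to one methoxy group and para to the other, as in the known twofold bromination of 1,2,3-trimethoxybenzene, leaving the C–H between the two bromines.

Step 3
Reactants: 3 3-(benzyloxy)-1,5-dibromo-2,4-dimethoxybenzene
Product: 6 3-(benzyloxy)-5-bromo-2,4-dimethoxyphenol, via aryllithium 4 (not isolated), via lithium aryltrimethoxyborate 5 (not isolated)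
Conditions: n-BuLi (1.0 equiv), THF, −78 °C; B(OMe)3, −78 °C to rt; AcOH, 30% H2O2, 0 °C to rt
Reagents that add atoms: hydrogen peroxide, OO
Why: Bromine–lithium exchange at one of two equivalent bromides (one equivalent of n-BuLi at −78 °C should stop after the first exchange), borylation and oxidative C–B to C–O migration, the standard aryl bromide to phenol sequence.

Step 4
Reactants: 6 3-(benzyloxy)-5-bromo-2,4-dimethoxyphenol
Product: 7 1,3-bis(benzyloxy)-5-bromo-2,4-dimethoxybenzene
Conditions: BnBr, K2CO3, DMF, rt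
Reagents that add atoms: benzyl bromide, BrCc1ccccc1
Why: Williamson etherification of the only free hydroxyl, which fixes the future C5 oxygen as its benzyl ether before the second oxygen is unveiled.

Step 5
Reactants: 7 1,3-bis(benzyloxy)-5-bromo-2,4-dimethoxybenzene
Product: 10 3,5-bis(benzyloxy)-2,4-dimethoxyphenol, via aryllithium 8 (not isolated), via lithium aryltrimethoxyborate 9 (not isolated)
Conditions: n-BuLi (1.1 equiv), THF, −78 °C; B(OMe)3, −78 °C to rt; AcOH, 30% H2O2, 0 °C to rt
Reagents that add atoms: hydrogen peroxide, OO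
Why: Bromine–lithium exchange, borylation and peroxide oxidation as in step 3; the exchange is far faster than deprotonation of the benzyl ethers at −78 °C.

Step 6
Reactants: 10 3,5-bis(benzyloxy)-2,4-dimethoxyphenol
Product: 11 3,5-bis(benzyloxy)-2-iodo-4,6-dimethoxyphenol
Conditions: NIS (1.05 equiv), MeCN, 0 °C, dark
Reagents that add atoms: N-iodosuccinimide, O=C1CCC(=O)N1I
Why: Electrophilic iodination ortho to a free phenol; the oxygenated ring has one C–H left, flanked by OH and OBn, so the regiochemistry is fixed.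

Step 7
Reactants: 12 2,5-dimethoxybenzaldehyde
Product: 14 2,5-dimethoxyphenol, via 2,5-dimethoxyphenyl formate 13 (not isolated)
Conditions: mCPBA, CH2Cl2, rt; then K2CO3 (cat.), MeOH, rt
Reagents that add atoms: meta-chloroperoxybenzoic acid, OOC(=O)c1cccc(Cl)c1
Why: Baeyer–Villiger oxidation of an electron-rich benzaldehyde (Dakin-type aryl migration) followed by methanolysis of the aryl formate.

Step 8
Reactants: 14 2,5-dimethoxyphenol
Product: 15 2-(benzyloxy)-1,4-dimethoxybenzene
Conditions: BnBr, K2CO3, DMF, rt
Reagents that add atoms: benzyl bromide, BrCc1ccccc1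
Why: Williamson etherification of the single phenol.

Step 9
Reactants: 15 2-(benzyloxy)-1,4-dimethoxybenzene
Product: 17 4-(benzyloxy)-2,5-dimethoxybenzaldehyde, via aryl iminium salt 16 (not isolated)
Conditions: POCl3, DMF, 0 °C to 70 °C; then H2O, 50 °C
Reagents that add atoms: N,N-dimethylformamide, CN(C)C=O; water, O
Why: Vilsmeier–Haack formylation; attack should occur para to the benzyloxy group and ortho to a methoxy group, as 1,2,4-trialkoxybenzenes give 2,4,5-trialkoxybenzaldehydes.

Step 10
Reactants: 17 4-(benzyloxy)-2,5-dimethoxybenzaldehyde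
Product: 19 1-(benzyloxy)-4-ethynyl-2,5-dimethoxybenzene, via diazoalkene 18 (not isolated)
Conditions: dimethyl (1-diazo-2-oxopropyl)phosphonate, K2CO3, MeOH, rt
Reagents that add atoms: dimethyl (1-diazo-2-oxopropyl)phosphonate (Bestmann–Ohira reagent), CC(=O)C(=[N+]=[N-])P(=O)(OC)OC
Why: Seyferth–Gilbert homologation in the Ohira–Bestmann variant; the diazophosphonate anion olefinates the aldehyde, and loss of N2 with a 1,2-hydrogen shift gives the terminal alkyne under conditions that leave the benzyl ether alone.

Step 11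
Reactants: 11 3,5-bis(benzyloxy)-2-iodo-4,6-dimethoxyphenol; 19 1-(benzyloxy)-4-ethynyl-2,5-dimethoxybenzene; 20 carbon monoxide
Product: 23 5,7-bis(benzyloxy)-2-[4-(benzyloxy)-2,5-dimethoxyphenyl]-6,8-dimethoxy-4H-chromen-4-one, via ynone 21 (not isolated), via enaminone 22 (not isolated)
Conditions: PdCl2(PPh3)2 (5 mol %), CO (10 bar), Et2NH, 110 °C
Reagents that add atoms: none
Why: PdCl2(PPh3)2, a divalent palladium precatalyst, is reduced in the CO/amine medium to zerovalent palladium, which inserts into the C–I bond of 11; CO insertion gives an aroyl-palladium species, the amine-deprotonated alkyne 19 is transferred to palladium, and reductive elimination releases ynone 21, in which CO has become C4 (bonds C4a–C4 and C4–C3). Diethylamine then adds to the β-carbon of the ynone to give enaminone 22, and the ortho phenol oxygen attacks that same carbon with loss of the amine, forming O1–C2. The closest known reaction type is the palladium-catalysed carbonylative annulation of ortho-iodophenols with terminal acetylenes in a secondary amine, which gives flavones and chromones. Ring C is the only ring closed, in a 6-endo mode (addition–elimination at the enaminone carbon, formally 6-endo-dig on the ynone), and no stereocentre is created. Three selectivities are needed: CO uptake before alkyne transfer (copper-free medium, CO pressure, and the ready CO insertion of an electron-rich, doubly ortho-substituted aryl-palladium), capture of the aroyl-palladium by the alkyne before the amine can form an amide, and six- over five-membered closure, for which the enaminone pathway opened by the secondary amine disfavours 5-exo aurone formation. Ring A regiochemistry is not in play, because iodine sits on the only carbon of 11 that bears no oxygen, next to the single free hydroxyl.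

Step 12
Reactants: 23 5,7-bis(benzyloxy)-2-[4-(benzyloxy)-2,5-dimethoxyphenyl]-6,8-dimethoxy-4H-chromen-4-one
Product: 26 5,7-bis(benzyloxy)-2-[4-(benzyloxy)-2,5-dimethoxyphenyl]-3-hydroxy-6,8-dimethoxy-4H-chromen-4-one, via 3-lithioflavone 24 (not isolated), via lithium trimethoxyborate 25 (not isolated)
Conditions: LiN(i-Pr)2 (2 equiv), THF, −78 °C; B(OMe)3, −78 °C to 0 °C; AcOH, 30% H2O2, 0 °C to rt
Reagents that add atoms: hydrogen peroxide, OO
Why: Deprotonation of the flavone at C3 (the only ring C–H, acidified by the adjacent carbonyl and ring oxygen and assisted by the 2'-methoxy group), borylation and peroxide oxidation, the known lithiation route from flavones to flavonols; the amide base should not touch the benzyl ethers at −78 °C.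

Step 13
Reactants: 26 5,7-bis(benzyloxy)-2-[4-(benzyloxy)-2,5-dimethoxyphenyl]-3-hydroxy-6,8-dimethoxy-4H-chromen-4-one
Product: 27 5,7-bis(benzyloxy)-2-[4-(benzyloxy)-2,5-dimethoxyphenyl]-3,6,8-trimethoxy-4H-chromen-4-one
Conditions: MeI, K2CO3, acetone, reflux
Reagents that add atoms: iodomethane, CI
Why: Williamson O-methylation of the 3-hydroxyl, the only free OH in the molecule.

Step 14
Reactants: 27 5,7-bis(benzyloxy)-2-[4-(benzyloxy)-2,5-dimethoxyphenyl]-3,6,8-trimethoxy-4H-chromen-4-one
Product: 28 5,7-dihydroxy-2-(4-hydroxy-2,5-dimethoxyphenyl)-3,6,8-trimethoxy-4H-chromen-4-one (5,7,4'-trihydroxy-3,6,8,2',5'-pentamethoxyflavone)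
Conditions: H2 (1 bar), 10% Pd/C, THF/MeOH, rt
Reagents that add atoms: none
Why: Catalytic hydrogenolysis of three benzyl aryl ethers; the tetrasubstituted, donor-substituted C2=C3 bond of the 3-methoxyflavone and the methyl ethers should not react at 1 bar.

**Compound list**

1 | 2,6-dimethoxyphenol (syringol) | COc1cccc(OC)c1O | starting material
2 | 2-(benzyloxy)-1,3-dimethoxybenzene | COc1cccc(OC)c1OCc1ccccc1 | intermediate
3 | 3-(benzyloxy)-1,5-dibromo-2,4-dimethoxybenzene | COc1c(Br)cc(Br)c(OC)c1OCc1ccccc1 | intermediate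
4 | [3-(benzyloxy)-5-bromo-2,4-dimethoxyphenyl]lithium | [Li]c1cc(Br)c(OC)c(OCc2ccccc2)c1OC | intermediate (not isolated)
5 | lithium [3-(benzyloxy)-5-bromo-2,4-dimethoxyphenyl]trimethoxyborate | [Li+].CO[B-](OC)(OC)c1cc(Br)c(OC)c(OCc2ccccc2)c1OC | intermediate (not isolated)
6 | 3-(benzyloxy)-5-bromo-2,4-dimethoxyphenol | COc1c(O)cc(Br)c(OC)c1OCc1ccccc1 | intermediate
7 | 1,3-bis(benzyloxy)-5-bromo-2,4-dimethoxybenzene | COc1c(OCc2ccccc2)cc(Br)c(OC)c1OCc1ccccc1 | intermediate
8 | [3,5-bis(benzyloxy)-2,4-dimethoxyphenyl]lithium | [Li]c1cc(OCc2ccccc2)c(OC)c(OCc2ccccc2)c1OC | intermediate (not isolated)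
9 | lithium [3,5-bis(benzyloxy)-2,4-dimethoxyphenyl]trimethoxyborate | [Li+].CO[B-](OC)(OC)c1cc(OCc2ccccc2)c(OC)c(OCc2ccccc2)c1OC | intermediate (not isolated)
10 | 3,5-bis(benzyloxy)-2,4-dimethoxyphenol | COc1c(O)cc(OCc2ccccc2)c(OC)c1OCc1ccccc1 | intermediate
11 | 3,5-bis(benzyloxy)-2-iodo-4,6-dimethoxyphenol | COc1c(O)c(I)c(OCc2ccccc2)c(OC)c1OCc1ccccc1 | intermediate
12 | 2,5-dimethoxybenzaldehyde | COc1ccc(OC)c(C=O)c1 | starting material
13 | 2,5-dimethoxyphenyl formate | COc1ccc(OC)c(OC=O)c1 | intermediate (not isolated)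
14 | 2,5-dimethoxyphenol | COc1ccc(OC)c(O)c1 | intermediate
15 | 2-(benzyloxy)-1,4-dimethoxybenzene | COc1ccc(OC)c(OCc2ccccc2)c1 | intermediate
16 | N-[4-(benzyloxy)-2,5-dimethoxybenzylidene]-N-methylmethanaminium dichlorophosphate | COc1cc(C=[N+](C)C)c(OC)cc1OCc1ccccc1.[O-]P(Cl)(Cl)=O | intermediate (not isolated)
17 | 4-(benzyloxy)-2,5-dimethoxybenzaldehyde | COc1cc(C=O)c(OC)cc1OCc1ccccc1 | intermediate
18 | 1-(benzyloxy)-4-(2-diazoethenyl)-2,5-dimethoxybenzene | COc1cc(C=C=[N+]=[N-])c(OC)cc1OCc1ccccc1 | intermediate (not isolated)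
19 | 1-(benzyloxy)-4-ethynyl-2,5-dimethoxybenzene | COc1cc(C#C)c(OC)cc1OCc1ccccc1 | intermediate
20 | carbon monoxide | [C-]#[O+] | starting material
21 | 1-[2,4-bis(benzyloxy)-6-hydroxy-3,5-dimethoxyphenyl]-3-[4-(benzyloxy)-2,5-dimethoxyphenyl]prop-2-yn-1-one | COc1cc(C#CC(=O)c2c(O)c(OC)c(OCc3ccccc3)c(OC)c2OCc2ccccc2)c(OC)cc1OCc1ccccc1 | intermediate (not isolated)
22 | 1-[2,4-bis(benzyloxy)-6-hydroxy-3,5-dimethoxyphenyl]-3-[4-(benzyloxy)-2,5-dimethoxyphenyl]-3-(diethylamino)prop-2-en-1-one (alkene geometry not fixed; either isomer can close) | CCN(CC)C(=CC(=O)c1c(O)c(OC)c(OCc2ccccc2)c(OC)c1OCc1ccccc1)c1cc(OC)c(OCc2ccccc2)cc1OC | intermediate (not isolated)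
23 | 5,7-bis(benzyloxy)-2-[4-(benzyloxy)-2,5-dimethoxyphenyl]-6,8-dimethoxy-4H-chromen-4-one | COc1cc(-c2cc(=O)c3c(OCc4ccccc4)c(OC)c(OCc4ccccc4)c(OC)c3o2)c(OC)cc1OCc1ccccc1 | intermediate
24 | {5,7-bis(benzyloxy)-2-[4-(benzyloxy)-2,5-dimethoxyphenyl]-6,8-dimethoxy-4-oxo-4H-chromen-3-yl}lithium | COc1cc(-c2oc3c(OC)c(OCc4ccccc4)c(OC)c(OCc4ccccc4)c3c(=O)c2[Li])c(OC)cc1OCc1ccccc1 | intermediate (not isolated)
25 | lithium {5,7-bis(benzyloxy)-2-[4-(benzyloxy)-2,5-dimethoxyphenyl]-6,8-dimethoxy-4-oxo-4H-chromen-3-yl}trimethoxyborate | [Li+].COc1cc(-c2oc3c(OC)c(OCc4ccccc4)c(OC)c(OCc4ccccc4)c3c(=O)c2[B-](OC)(OC)OC)c(OC)cc1OCc1ccccc1 | intermediate (not isolated)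
26 | 5,7-bis(benzyloxy)-2-[4-(benzyloxy)-2,5-dimethoxyphenyl]-3-hydroxy-6,8-dimethoxy-4H-chromen-4-one | COc1cc(-c2oc3c(OC)c(OCc4ccccc4)c(OC)c(OCc4ccccc4)c3c(=O)c2O)c(OC)cc1OCc1ccccc1 | intermediate
27 | 5,7-bis(benzyloxy)-2-[4-(benzyloxy)-2,5-dimethoxyphenyl]-3,6,8-trimethoxy-4H-chromen-4-one | COc1cc(-c2oc3c(OC)c(OCc4ccccc4)c(OC)c(OCc4ccccc4)c3c(=O)c2OC)c(OC)cc1OCc1ccccc1 | intermediate
28 | 5,7-dihydroxy-2-(4-hydroxy-2,5-dimethoxyphenyl)-3,6,8-trimethoxy-4H-chromen-4-one | COc1cc(-c2oc3c(OC)c(O)c(OC)c(O)c3c(=O)c2OC)c(OC)cc1O | target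

**Step count**

Total steps: 14. Longest linear sequence: 10 steps (steps 1–6, then 11–14); the ring B branch (steps 7–10) joins at step 11.

**Steps most likely to fail, with fallbacks**

Step 11. The doubly ortho-substituted, very electron-rich iodide may enter the catalytic cycle slowly. The aroyl-palladium species may be intercepted by diethylamine to give an amide, or the alkyne may couple without CO uptake and then close to a benzofuran. The fallback sets out from 10 and comes back at ynone 21, and from there at 23; it brings in C4 as a formyl carbon instead of CO and needs no palladium. Phenol 10 would be ortho-formylated at its only free position with MgCl2, Et3N and paraformaldehyde in MeCN at reflux to give 2,4-bis(benzyloxy)-6-hydroxy-3,5-dimethoxybenzaldehyde F1. The lithium acetylide of 19 (n-BuLi, THF, −78 °C, 2.2 equiv, the first equivalent being spent on the phenol) would add to F1 to give racemic 3,5-bis(benzyloxy)-2-{3-[4-(benzyloxy)-2,5-dimethoxyphenyl]-1-hydroxyprop-2-yn-1-yl}-4,6-dimethoxyphenol F2. This would be oxidised without delay with MnO2 in CH2Cl2 to ynone 21, and Et2NH in EtOH at rt should then close 21 to flavone 23 through enaminone 22.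

Step 12. Deprotonation may be incomplete or go astray (benzylic C–H of the benzyl ethers, opening of the pyranone by the amide base), so that boron is not placed at C3. The fallback sets out from 23 and comes back at 26; it delivers the oxygen electrophilically. Dimethyldioxirane in acetone/CH2Cl2 at 0 °C should epoxidise the C2=C3 bond to racemic 5,7-bis(benzyloxy)-2-[4-(benzyloxy)-2,5-dimethoxyphenyl]-2,3-epoxy-6,8-dimethoxychroman-4-one F3. A catalytic amount of p-toluenesulfonic acid in CH2Cl2 should then open the oxirane at C2 and, after loss of the C3 proton, give flavonol 26.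

Step 3. The exchange may run on to the dilithio species, or the aryllithium may be protonated, giving mixtures of unchanged, mono- and di-functionalised material. The fallback sets out from 3 and comes back at 10; it replaces both bromides at once and separates the two oxygens afterwards. Palladium-catalysed hydroxylation (Pd2(dba)3, 2-di-tert-butylphosphino-2',4',6'-triisopropylbiphenyl, KOH, 1,4-dioxane/H2O, 100 °C) should give the symmetric 5-(benzyloxy)-4,6-dimethoxybenzene-1,3-diol F4. Mono-benzylation of one of its two equivalent hydroxyls with one equivalent of BnBr and K2CO3 in acetone should give 10 after chromatographic separation, with recovered diol recycled; 10 then enters step 6.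

**Further compounds**

F1 | step 11 | 2,4-bis(benzyloxy)-6-hydroxy-3,5-dimethoxybenzaldehyde | COc1c(O)c(C=O)c(OCc2ccccc2)c(OC)c1OCc1ccccc1
F2 | step 11 | rac-3,5-bis(benzyloxy)-2-{3-[4-(benzyloxy)-2,5-dimethoxyphenyl]-1-hydroxyprop-2-yn-1-yl}-4,6-dimethoxyphenol | COc1cc(C#CC(O)c2c(O)c(OC)c(OCc3ccccc3)c(OC)c2OCc2ccccc2)c(OC)cc1OCc1ccccc1
F3 | step 12 | rac-5,7-bis(benzyloxy)-2-[4-(benzyloxy)-2,5-dimethoxyphenyl]-2,3-epoxy-6,8-dimethoxychroman-4-one (cis-fused oxirane, one enantiomer drawn) | O=C1c2c(OCc3ccccc3)c(OC)c(OCc3ccccc3)c(OC)c2O[C@]2(c3cc(OC)c(OCc4ccccc4)cc3OC)O[C@H]12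
F4 | step 3 | 5-(benzyloxy)-4,6-dimethoxybenzene-1,3-diol | COc1c(O)cc(O)c(OC)c1OCc1ccccc1
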